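The readings were computed for substances that don't exist.

At late times the alder run stands still: from 10.0 h on, its substrate readings lie around 41.5 % and its target readings around 19.2 % of the charge.

| flask | substrate | partner | remark | time |
|---|---|---|---|---|
| birch | 0.020 M | 0.030 M | the very flask that is asked about, followed so far |  |
| alder | 0.010 M | 0.030 M | run made earlier |  |
| flask | 0.020 M | 0.0300 M |  | 40 h |

| run | time / h | substrate / % | target / % |
|---|---|---|---|
| birch | 0.250 | 83.9 | 15.8 |
| birch | 0.500 | 74.5 | 20.4 |
| birch | 0.833 | 68.5 | 23.7 |
| birch | 1.50 | 65.4 | 20.8 |
| birch | 3.00 | 55.4 | 19.4 |
| alder | 3.00 | 50.5 | 21.6 |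
| alder | 6.00 | 43.2 | 20.0 |
| alder | 10.0 | 41.6 | 19.0 |
| alder | 12.0 | 40.2 | 19.6 |
| alder | 15.0 | 42.6 | 18.9 |

(standard deviation of a reading: 1 percentage point)

* the state of affairs at 40 h: stopped, and by what, or still going (forward and back rates have come level / it is still moving / all of the substrate has reacted / the partner has run out first)
* conversion of substrate at 40 h
* amount of target at 40 h, in percent of the substrate charged
* amount of isomer of the product at 40 h, in percent of the substrate charged
* amount of target if the flask were left three thousand times as long, in percent of the substrate charged

- what was read earlier has a scatter of 1 percentage point, one standard deviation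
- reactions considered so far: substrate + partner <-> target; target <-> isomer of the product
- the reaction counts as stopped when no species that holds the substrate changes by six tenths of a point or more over the second half of the time

I take the substrate that has reacted to be target plus isomer of the product, and the alder run then holds free partner b = 0.0241 M. From this I get Q = 58.5 L mol⁻¹, the level ratio: substrate reacted over substrate left, per unit of free partner, an apparent equilibrium constant. Once both steps are level at this temperature, the fraction of substrate left is s = 1/(1 + Qb), but b depends on s, so I go round.

In the birch flask, alder's s gives b = 0.0183 M and s = 48.3 %. Put back, that gives b = 0.0197 M and s = 46.5 %, and once more s = 47.0 %.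

Since 40 h is later than 10.0 h, I expect the birch flask to be level, with conversion 53.0 %. With alder's target share of the reacted substrate, 32.7 %, target is 17.3 %.

The forecast, differing from this in the last digits, says forward and back rates have come level, conversion 53.1 %, target 17.5 %, isomer of the product 35.5 %, and 17.5 % of target at the long time: “Longer standing should change nothing.”

The birch flask gives forward and back rates have come level, with conversion 53.3 %, target 17.2 %, isomer of the product 36.1 %, and 17.2 % of target at the long time.

    substrate + partner ⇌ target (K = 19.0 L mol⁻¹, k = 0.560 L mol⁻¹ min⁻¹)
    target ⇌ isomer of the product (K = 2.10, k = 0.00910 min⁻¹)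

The neighbouring flask is the birch recipe with 0.12 M of partner, above the 0.0511 M at which target in the birch recipe has moved by 5 points. With Q and b taken as charged, s = 12.5 %. Put back, b = 0.102 M and s = 14.3 %, so alder's share gives target 28.0 %. At 40.0 h, the neighbouring flask holds target 27.7 % and substrate 14.2 %.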